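| setting | amber | grey | Saturday's | Monday's | Tuesday's |
|---|---|---|---|---|---|
| substrate | 11 mM | 22 mM | 11 mM | 11 mM | 11 mM (fed, over 3.0 h) |
| partner | 10.4 mM | 10.4 mM | 10.4 mM (fed, over 3.0 h) | 10.4 mM | 10.4 mM |
| remark | run made earlier | run made earlier | all else is in the flask from the start; the feed brings no volume worth counting | everything together at the start | all else is in the flask from the start; the feed brings no volume worth counting |
| time |  |  | 15 h | 15 h | 15 h |

- amber (time / h: product / %): 1.33: 56.6; 2.00: 62.3; 3.00: 64.7; 5.00: 65.4; 10.0: 67.5; 15.0: 66.0
- grey (time / min: product / %): 15.0: 23.2; 30.0: 30.9; 50.0: 34.6; 60.0: 36.2; 80.0: 38.6; 90.0: 39.3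

(readings scatter by 0.5 percentage points)

- the flask that comes out highest in amount of product, in percent of the substrate charged, or "all alike" when all lie within 1.5 percentage points (Saturday's / Monday's / Tuesday's / all alike)
- product at the end, in percent of the substrate charged, Saturday's
- product at the end, in percent of the substrate charged, Monday's
- product at the end, in percent of the substrate charged, Tuesday's

- the analysis behind the earlier runs scatters by 0.5 percentage points, standard deviation
- reactions considered so far: substrate + partner -> product; partner -> decomposed reagent

The amber run could not turn all its substrate into product: its partner, the limiting reagent, allowed 94.5%, yet the last three readings average 66.3%. So I followed the rate. In the grey run, product formed at 20.4 mM/h over the first 15.0 min and at 6.78 mM/h over the next window, a slowing by a factor of 3.01. Taking the rate as proportional to substrate, lost substrate explains a factor of 1.21, which leaves 2.49 for lost partner.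

Accumulated, that slowing ends in a plateau, and I took the partner missing from the product as decomposed. Amber's ratio of product to decomposed partner is 2.35, and its mean substrate, replacing the curve by the mean of start and end, is 7.35 mM. Their quotient is what I carried, the capture factor, a selectivity factor per unit of mean substrate: 0.319 /mM. I took nothing from the grey run for it, since its readings were still rising, from 36.2% at 60.0 min to 39.3% at 90.0 min, and partner still in that flask would have been counted as decomposed.

For Tuesday's, I let substrate rise straight from nothing to what finally remains, and the factor gave 46.0%. The forecast named Saturday's highest, with 67%, 66.2% for Monday's and 42% for Tuesday's, which lies below mine, saying “Feeding substrate starves the partner of substrate while it decomposes”.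

The flasks gave 63.2% for Saturday's, 66.9% for Monday's and 48.1% for Tuesday's, so Monday's came highest.

    substrate + partner → product, rate k1*[substrate]*[partner]^1.5 (k = 1800 /M^1.5/h)
    partner → decomposed reagent (k = 0.270 /h)

The largest single effect on the gap between Monday's and Tuesday's is the step from partner to decomposed reagent: without it the gap shrinks from 19 percentage points to 0.68 points. Tuesday's ended with a ratio of product to decomposed reagent of 1.04, and the capture factor times its mean substrate of 3.15 mM over the first 3.0 h gives 1.00. Monday's recipe with 19 mM of substrate, reckoned by the factor at 45.1%, gave 45.7%.

(The data stem from a simulated flask with made-up constants, and the scatter is random.)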